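## Retrosynthetic overview

1. Target 28 comes from 7-O-acetylation of triol 27. Its (12E)-12,14-diene comes from two Wittig reactions on lactol 25, in which the C12 aldehyde is held by the 8α-hydroxyl.
2. The ring B oxygens come from the C7–C8 enone 21: α-face osmylation (8α-OH), C7 epimerisation (7β-OH), α-face hydride at C6 (6β-OH). The enone comes from Saegusa–Ito oxidation of the C6 silyl enol ether of 18, after C11 has been homologated to C12.
3. The strategy rests on ring B: the ring-fusion bond C5–C10 and the bond C8–C9 are the two σ bonds of a Diels–Alder cyclohexene. Its diene C5=C6–C7=C8 carries the C6 oxygen as a silyl enol ether; its dienophile C9=C10 carries C11 as the formyl group.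
4. The acyclic trienal 17 comes from keto enoate 13 (Horner–Wadsworth–Emmons, kinetic silyl dienol ether), dione 11, an acetaldehyde aldol condensation on keto ketal 5, and copper-catalysed conjugate addition of a ketal Grignard reagent to mesityl oxide (C4 quaternary carbon).
5. Ring order: rings A and B close together in step 9 (ring A through the C1–C4 tether); no ring is made earlier.

Key step: step 9

Assumption: the enal binds the protonated oxazaborolidine through its formyl C–H···O contact in the s-trans form; on that model the catalyst from (R)-α,α-diphenylprolinol leaves open the enal face that leads to the 10β-methyl series, and the (S)-catalyst would be used instead if the sense of induction proved opposite.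

Remark: compound 1, the ethylene ketal of 5-chloropentan-2-one, is bought as such. Ring compounds 18–28 carry labdane numbering (C11 on C9, C17 = methyl on C8, C20 = methyl on C10; β = same side as the C10 methyl).

## Route

Step 1
Reactants: 1 2-(3-chloropropyl)-2-methyl-1,3-dioxolane; 2 mesityl oxide
Product: 5 4,4-dimethyl-7-(2-methyl-1,3-dioxolan-2-yl)heptan-2-one, via Grignard reagent 3 (not isolated), via trimethylsilyl enol ether 4 (not isolated)
Conditions: Mg, THF, reflux; then CuBr·SMe2 (10 mol %), Me3SiCl, 2, THF, −40 → 0 °C; then K2CO3, MeOH, rt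
Reagents that add atoms: none
Why: Copper-catalysed conjugate addition of the primary alkyl Grignard reagent to the β,β-disubstituted enone, with Me3SiCl trapping the enolate as 4, builds the C4 quaternary carbon, and the mild methanolysis frees the ketone while the dioxolane stays intact.

Step 2
Reactants: 5 4,4-dimethyl-7-(2-methyl-1,3-dioxolan-2-yl)heptan-2-one; 6 acetaldehyde
Product: 8 2-hydroxy-6,6-dimethyl-9-(2-methyl-1,3-dioxolan-2-yl)nonan-4-one (racemic carbinol), via lithium enolate 7 (not isolated)
Conditions: LiN(i-Pr)2, THF, −78 °C; MeCHO, −78 °C; aq. NH4Cl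
Reagents that add atoms: none
Why: Kinetic deprotonation by the hindered amide occurs at the methyl group and not at the neopentyl-type CH2, so the directed aldol addition extends the chain at C7; the carbinol centre forms as a racemate and is removed in step 3.

Step 3
Reactants: 8 2-hydroxy-6,6-dimethyl-9-(2-methyl-1,3-dioxolan-2-yl)nonan-4-one
Product: 10 (E)-6,6-dimethyl-9-(2-methyl-1,3-dioxolan-2-yl)non-2-en-4-one, via mesylate 9 (not isolated)
Conditions: MeSO2Cl, Et3N, CH2Cl2, 0 °C; then DBU, rt
Reagents that add atoms: none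
Why: Mesylation followed by base-induced β-elimination of the β-mesyloxy ketone should give the conjugated enone in its favoured (E) geometry.

Step 4
Reactants: 10 (E)-6,6-dimethyl-9-(2-methyl-1,3-dioxolan-2-yl)non-2-en-4-one
Product: 11 (E)-6,6-dimethylundec-9-ene-2,8-dione
Conditions: pyridinium p-toluenesulfonate (cat.), acetone/H2O, 50 °C
Reagents that add atoms: water, O
Why: Acid-catalysed ketal hydrolysis unmasks the methyl ketone under conditions that leave the enone untouched.

Step 5
Reactants: 11 (E)-6,6-dimethylundec-9-ene-2,8-dione; 12 triethyl phosphonoacetate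
Product: 13 ethyl (2E,10E)-3,7,7-trimethyl-9-oxododeca-2,10-dienoate
Conditions: NaH, THF, 0 °C → rt; chromatography
Reagents that add atoms: none
Why: Horner–Wadsworth–Emmons olefination should take place at the unhindered saturated methyl ketone rather than at the conjugated, neopentyl-flanked enone carbonyl and should favour the (2E)-enoate, the (2Z)-isomer being removed by chromatography.

Step 6
Reactants: 13 ethyl (2E,10E)-3,7,7-trimethyl-9-oxododeca-2,10-dienoate
Product: 15 ethyl (2E,8Z,10E)-3,7,7-trimethyl-9-(triisopropylsilyloxy)dodeca-2,8,10-trienoate, via potassium dienolate 14 (not isolated)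
Conditions: KN(SiMe3)2, THF, −78 °C; i-Pr3SiOTf, −78 → 0 °C
Reagents that add atoms: triisopropylsilyl trifluoromethanesulfonate, CC(C)[Si](C(C)C)(C(C)C)OS(=O)(=O)C(F)(F)F
Why: Kinetic α′-deprotonation of the enone (far more acidic than the γ-position of the β,β-disubstituted enoate) and O-silylation of the cross-conjugated enolate give the 2-silyloxy diene, the (8Z) geometry following from allylic strain that keeps the bulky C7 group away from the propenyl group.

Step 7
Reactants: 15 ethyl (2E,8Z,10E)-3,7,7-trimethyl-9-(triisopropylsilyloxy)dodeca-2,8,10-trienoate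
Product: 16 (2E,8Z,10E)-3,7,7-trimethyl-9-(triisopropylsilyloxy)dodeca-2,8,10-trien-1-ol
Conditions: i-Bu2AlH, CH2Cl2, −78 °C; aq. potassium sodium tartrate
Reagents that add atoms: none
Why: 1,2-Reduction of the conjugated ester by the aluminium hydride gives the allylic alcohol, the hindered silyl dienol ether being inert to hydride.

Step 8
Reactants: 16 (2E,8Z,10E)-3,7,7-trimethyl-9-(triisopropylsilyloxy)dodeca-2,8,10-trien-1-ol
Product: 17 (2E,8Z,10E)-3,7,7-trimethyl-9-(triisopropylsilyloxy)dodeca-2,8,10-trienal
Conditions: MnO2 (activated, excess), CH2Cl2, rt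
Reagents that add atoms: none
Why: Allylic oxidation on MnO2 under neutral conditions should give the enal without E/Z isomerisation and without harm to the acid-sensitive silyl dienol ether.

Step 9
Reactants: 17 (2E,8Z,10E)-3,7,7-trimethyl-9-(triisopropylsilyloxy)dodeca-2,8,10-trienal
Product: 18 6-(triisopropylsilyloxy)drim-6-en-11-al (5α-H, 8α-H with 8β-methyl, 9β-formyl, 10β-methyl)
Conditions: (R)-3,3-diphenyl-1-(o-tolyl)tetrahydro-1H,3H-pyrrolo[1,2-c][1,3,2]oxazaborole (20 mol %), HNTf2 (18 mol %), CH2Cl2, high dilution, −78 → −40 °C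
Reagents that add atoms: none
Why: Proposed new method: the protonated oxazaborolidine binds the formyl oxygen and lowers the enal LUMO, so the silyloxy diene adds in a concerted but asynchronous [4+2] in which the C5–C10 bond (nucleophilic diene terminus C5 to the enal β-carbon) runs ahead of C8–C9; the closest known reactions are oxazaborolidinium-catalysed additions of 2-silyloxy dienes to 2-substituted enals and Lewis-acid-promoted type-one intramolecular Diels–Alder reactions of 1,7,9-decatrienals, and the new element is a β,β-disubstituted enal under asymmetric catalysis. Ring B closes as the new cyclohexene through both σ bonds of the cycloaddition, and ring A closes at the same time through the C5–C10 bond because the four-carbon tether C1–C4 already joins C5 and C10 (six-membered, chair-like tether). C9 and C10 are set relative to each other by the (E)-enal geometry (suprafacial addition, 10-methyl cis to 9-formyl), C5 relative to C10 by the endo-formyl/exo-tether transition state (trans fusion, 5α-H), C8 by the (E)-propenyl terminus (8β-methyl, erased in step 11), and the absolute sense by the catalyst, which shields one enal face. The step needs endo and π-facial selectivity: the first is secured by the Lewis-acid-bound formyl group and the (8Z)-silyl enol ether that puts the tether outside on the diene, the second by the catalyst; the gem-dimethyl group at C4 favours the folded conformer and intramolecularity offsets the hindered dienophile.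

Step 10
Reactants: 18 6-(triisopropylsilyloxy)drim-6-en-11-al
Product: 19 12-methoxy-6-(triisopropylsilyloxy)-13,14,15,16-tetranorlabda-6,11-diene (E/Z mixture at C11=C12)
Conditions: Ph3P(CH2OMe)Cl, KN(SiMe3)2, THF, 0 °C → rt
Reagents that add atoms: (methoxymethyl)triphenylphosphonium chloride, COC[P+](c1ccccc1)(c1ccccc1)c1ccccc1.[Cl-]
Why: Wittig methoxymethylenation adds C12 under basic conditions that the silyl enol ether tolerates, and it is run before the enone is made because in the C7–C8 enone the C9–H would be both α to the formyl group and γ to the ketone.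

Step 11
Reactants: 19 12-methoxy-6-(triisopropylsilyloxy)-13,14,15,16-tetranorlabda-6,11-diene
Product: 20 12-methoxy-13,14,15,16-tetranorlabda-7,11-dien-6-one
Conditions: Pd(OAc)2 (1.1 equiv), MeCN, rt → 40 °C
Reagents that add atoms: none
Why: In the Saegusa–Ito oxidation the silyl enol ether hands its enolate to Pd(OAc)2 and β-hydride elimination of the α-face C8–H gives the C7–C8 enone, erasing the C8 centre, whereas the methyl enol ether has no such transmetalation path.

Step 12
Reactants: 20 12-methoxy-13,14,15,16-tetranorlabda-7,11-dien-6-one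
Product: 21 12,12-dimethoxy-13,14,15,16-tetranorlabd-7-en-6-one
Conditions: MeOH, pyridinium p-toluenesulfonate (cat.), 0 °C → rt
Reagents that add atoms: methanol, CO
Why: Acid-catalysed addition of methanol to the enol ether through its oxocarbenium ion stores C12 as a dimethyl acetal that is inert to osmylation, base and hydride.

Step 13
Reactants: 21 12,12-dimethoxy-13,14,15,16-tetranorlabd-7-en-6-one
Product: 22 7α,8α-dihydroxy-12,12-dimethoxy-13,14,15,16-tetranorlabdan-6-one
Conditions: OsO4 (10 mol %), N-methylmorpholine N-oxide, pyridine (cat.), acetone/H2O, rt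
Reagents that add atoms: osmium tetroxide, O=[Os](=O)(=O)=O; N-methylmorpholine N-oxide, C[N+]1([O-])CCOCC1
Why: Catalytic syn-dihydroxylation of the trisubstituted enone should occur on the α face, opposite the axial C10 methyl group and the β-oriented C9 side chain, setting C8 (8α-OH, 8β-methyl) and C7 (7α-OH).

Step 14
Reactants: 22 7α,8α-dihydroxy-12,12-dimethoxy-13,14,15,16-tetranorlabdan-6-one
Product: 23 7β,8α-dihydroxy-12,12-dimethoxy-13,14,15,16-tetranorlabdan-6-one
Conditions: DBU (0.5 equiv), toluene, rt → 50 °C
Reagents that add atoms: none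
Why: Base-catalysed enolisation of the α-hydroxy ketone should epimerise C7 under thermodynamic control to the equatorial 7β-alcohol, which is hydrogen-bonded to the C6 carbonyl and free of 1,3-diaxial contacts, the amidine base in an aprotic solvent keeping retro-aldol opening of C7–C8 slow.

Step 15
Reactants: 23 7β,8α-dihydroxy-12,12-dimethoxy-13,14,15,16-tetranorlabdan-6-one
Product: 24 12,12-dimethoxy-13,14,15,16-tetranorlabdane-6β,7β,8α-triol
Conditions: NaBH4, MeOH, 0 °C
Reagents that add atoms: none
Why: In this substrate-controlled carbonyl reduction hydride should add to C6 from the α face, because the β face is screened by the axial methyl groups on C4, C8 and C10, giving the axial 6β-alcohol cis to the 7β-hydroxyl.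

Step 16
Reactants: 24 12,12-dimethoxy-13,14,15,16-tetranorlabdane-6β,7β,8α-triol
Product: 25 8α,12-epoxy-13,14,15,16-tetranorlabdane-6β,7β,12-triol (lactol, both C12 epimers)
Conditions: AcOH/THF/H2O (3:1:1), 40 °C
Reagents that add atoms: water, O
Why: Acid-catalysed acetal hydrolysis releases the C12 aldehyde, which the tertiary 8α-hydroxyl captures as a trans-fused five-membered lactol, so no oxidation is needed in the presence of the triol.

Step 17
Reactants: 25 8α,12-epoxy-13,14,15,16-tetranorlabdane-6β,7β,12-triol
Product: 26 (12E)-6β,7β,8α-trihydroxy-15-norlabd-12-en-14-al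
Conditions: Ph3P=C(Me)CHO (3 equiv), toluene, 90 °C
Reagents that add atoms: 2-(triphenylphosphoranylidene)propanal, CC(C=O)=P(c1ccccc1)(c1ccccc1)c1ccccc1
Why: Wittig olefination of the lactol through its open hydroxy-aldehyde form with the formyl-stabilised ylide should give the (E)-trisubstituted enal (formyl trans to C11), whose α-methyl group makes it a poor acceptor for oxa-Michael addition of the 8α-hydroxyl.

Step 18
Reactants: 26 (12E)-6β,7β,8α-trihydroxy-15-norlabd-12-en-14-al
Product: 27 (12E)-labda-12,14-diene-6β,7β,8α-triol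
Conditions: Ph3PCH3Br, KN(SiMe3)2 (6 equiv each), THF, −78 → 0 °C
Reagents that add atoms: methyltriphenylphosphonium bromide, C[P+](c1ccccc1)(c1ccccc1)c1ccccc1.[Br-]
Why: Wittig methylenation of the enal with excess non-stabilised ylide (the three hydroxyls are deprotonated first) completes the 12,14-diene without touching the C12=C13 geometry.

Step 19
Reactants: 27 (12E)-labda-12,14-diene-6β,7β,8α-triol
Product: 28 (12E)-7β-acetoxylabda-12,14-diene-6β,8α-diol (CNP0225877.1)
Conditions: Ac2O (1.2 equiv), pyridine, CH2Cl2, 0 °C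
Reagents that add atoms: acetic anhydride, CC(=O)OC(C)=O
Why: Acylation should be selective for the equatorial secondary 7β-hydroxyl, because the 6β-hydroxyl is axial between the C4 and C10 methyl groups and the 8α-hydroxyl is tertiary.

## Compound list

1 | 2-(3-chloropropyl)-2-methyl-1,3-dioxolane | CC1(CCCCl)OCCO1 | starting material
2 | mesityl oxide (4-methylpent-3-en-2-one) | CC(C)=CC(C)=O | starting material
3 | [3-(2-methyl-1,3-dioxolan-2-yl)propyl]magnesium chloride | CC1(CCC[Mg]Cl)OCCO1 | intermediate
4 | 4,4-dimethyl-7-(2-methyl-1,3-dioxolan-2-yl)-2-(trimethylsilyloxy)hept-2-ene (E/Z mixture) | CC(O[Si](C)(C)C)=CC(C)(C)CCCC1(C)OCCO1 | intermediate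
5 | 4,4-dimethyl-7-(2-methyl-1,3-dioxolan-2-yl)heptan-2-one | CC(=O)CC(C)(C)CCCC1(C)OCCO1 | intermediate
6 | acetaldehyde | CC=O | starting material
7 | lithium 4,4-dimethyl-7-(2-methyl-1,3-dioxolan-2-yl)hept-1-en-2-olate | C=C(O[Li])CC(C)(C)CCCC1(C)OCCO1 | intermediate
8 | 2-hydroxy-6,6-dimethyl-9-(2-methyl-1,3-dioxolan-2-yl)nonan-4-one (racemic) | CC(O)CC(=O)CC(C)(C)CCCC1(C)OCCO1 | intermediate
9 | 6,6-dimethyl-9-(2-methyl-1,3-dioxolan-2-yl)-4-oxononan-2-yl methanesulfonate | CC(OS(C)(=O)=O)CC(=O)CC(C)(C)CCCC1(C)OCCO1 | intermediate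
10 | (E)-6,6-dimethyl-9-(2-methyl-1,3-dioxolan-2-yl)non-2-en-4-one | C/C=C/C(=O)CC(C)(C)CCCC1(C)OCCO1 | intermediate
11 | (E)-6,6-dimethylundec-9-ene-2,8-dione | C/C=C/C(=O)CC(C)(C)CCCC(C)=O | intermediate
12 | triethyl phosphonoacetate | CCOC(=O)CP(=O)(OCC)OCC | starting material
13 | ethyl (2E,10E)-3,7,7-trimethyl-9-oxododeca-2,10-dienoate | CCOC(=O)/C=C(\C)CCCC(C)(C)CC(=O)/C=C/C | intermediate
14 | potassium (8Z)-dienolate of 13 | CCOC(=O)/C=C(\C)CCCC(C)(C)/C=C(O[K])/C=C/C | intermediate
15 | ethyl (2E,8Z,10E)-3,7,7-trimethyl-9-(triisopropylsilyloxy)dodeca-2,8,10-trienoate | CCOC(=O)/C=C(\C)CCCC(C)(C)/C=C(O[Si](C(C)C)(C(C)C)C(C)C)/C=C/C | intermediate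
16 | (2E,8Z,10E)-3,7,7-trimethyl-9-(triisopropylsilyloxy)dodeca-2,8,10-trien-1-ol | OC/C=C(\C)CCCC(C)(C)/C=C(O[Si](C(C)C)(C(C)C)C(C)C)/C=C/C | intermediate
17 | (2E,8Z,10E)-3,7,7-trimethyl-9-(triisopropylsilyloxy)dodeca-2,8,10-trienal | O=C/C=C(\C)CCCC(C)(C)/C=C(O[Si](C(C)C)(C(C)C)C(C)C)/C=C/C | intermediate
18 | 6-(triisopropylsilyloxy)drim-6-en-11-al (5α-H, 8α-H, 9β-CHO, 10β-Me) | O=C[C@H]1[C@@H](C)C=C(O[Si](C(C)C)(C(C)C)C(C)C)[C@H]2C(C)(C)CCC[C@@]21C | intermediate
19 | 12-methoxy-6-(triisopropylsilyloxy)-13,14,15,16-tetranorlabda-6,11-diene (E/Z at C11) | COC=C[C@H]1[C@@H](C)C=C(O[Si](C(C)C)(C(C)C)C(C)C)[C@H]2C(C)(C)CCC[C@@]21C | intermediate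
20 | 12-methoxy-13,14,15,16-tetranorlabda-7,11-dien-6-one | COC=C[C@H]1C(C)=CC(=O)[C@H]2C(C)(C)CCC[C@@]21C | intermediate
21 | 12,12-dimethoxy-13,14,15,16-tetranorlabd-7-en-6-one | COC(OC)C[C@H]1C(C)=CC(=O)[C@H]2C(C)(C)CCC[C@@]21C | intermediate
22 | 7α,8α-dihydroxy-12,12-dimethoxy-13,14,15,16-tetranorlabdan-6-one | COC(OC)C[C@H]1[C@](C)(O)[C@H](O)C(=O)[C@H]2C(C)(C)CCC[C@@]21C | intermediate
23 | 7β,8α-dihydroxy-12,12-dimethoxy-13,14,15,16-tetranorlabdan-6-one | COC(OC)C[C@H]1[C@](C)(O)[C@@H](O)C(=O)[C@H]2C(C)(C)CCC[C@@]21C | intermediate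
24 | 12,12-dimethoxy-13,14,15,16-tetranorlabdane-6β,7β,8α-triol | COC(OC)C[C@H]1[C@](C)(O)[C@@H](O)[C@@H](O)[C@H]2C(C)(C)CCC[C@@]21C | intermediate
25 | 8α,12-epoxy-13,14,15,16-tetranorlabdane-6β,7β,12-triol (C12 epimers) | OC3C[C@H]1[C@](C)(O3)[C@@H](O)[C@@H](O)[C@H]2C(C)(C)CCC[C@@]21C | intermediate
26 | (12E)-6β,7β,8α-trihydroxy-15-norlabd-12-en-14-al | O=C/C(C)=C/C[C@H]1[C@](C)(O)[C@@H](O)[C@@H](O)[C@H]2C(C)(C)CCC[C@@]21C | intermediate
27 | (12E)-labda-12,14-diene-6β,7β,8α-triol | C=C/C(C)=C/C[C@H]1[C@](C)(O)[C@@H](O)[C@@H](O)[C@H]2C(C)(C)CCC[C@@]21C | intermediate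
28 | (12E)-7β-acetoxylabda-12,14-diene-6β,8α-diol (CNP0225877.1) | C=C/C(C)=C/C[C@H]1[C@](C)(O)[C@@H](OC(C)=O)[C@@H](O)[C@H]2C(C)(C)CCC[C@@]21C | target

## Count and risks

Total steps: 19. Longest linear sequence: 19 steps (the route is fully linear from 1 and 2).

**Step 9.** The cycloaddition may fail through slow turnover with the hindered β,β-disubstituted enal. The strong acid may instead cause intermolecular Mukaiyama aldol addition to the activated formyl group or protodesilylation of the diene. Facial or endo selectivity may also be poor. The fallback uses known chemistry only; it sets out from 17 and comes back at 18. Trienal 17 would be cyclised without a catalyst in toluene at 160–180 °C (BHT, sealed tube). This thermal type-one intramolecular Diels–Alder reaction should give the trans-fused adduct as a racemate, racemic 6-(triisopropylsilyloxy)drim-6-en-11-al F1. NaBH4 in EtOH would reduce it to racemic 6-(triisopropylsilyloxy)drim-6-en-11-ol F2. Esterification with (S)-2-methoxy-2-phenylacetic acid (DCC, DMAP, CH2Cl2) and chromatographic separation of the two diastereomeric esters would give the (S)-2-methoxy-2-phenylacetate of the 5α-H, 10β-methyl enantiomer F3. K2CO3 in MeOH would release enantiomerically pure 6-(triisopropylsilyloxy)drim-6-en-11-ol F4. Parikh–Doering oxidation (SO3·pyridine, DMSO, Et3N) would return 18.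

**Step 14.** Epimerisation at C7 may stall at an unfavourable equilibrium. It may also be overtaken by α-ketol shift to the 7-ketone, retro-aldol opening of the C7–C8 bond, or dehydration. The fallback sets out from 22 and comes back at 23, under kinetic instead of thermodynamic control. The axial secondary hydroxyl would be triflated (Tf2O, pyridine, CH2Cl2, −20 °C) to give 8α-hydroxy-12,12-dimethoxy-6-oxo-13,14,15,16-tetranorlabdan-7α-yl trifluoromethanesulfonate F5. The cis tertiary 8α-hydroxyl cannot displace this group. Nitrite would then displace it with inversion (Bu4NNO2, DMF, rt; Lattrell–Dax inversion, the nitrite ester hydrolysing on work-up) to give 23.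

**Step 11.** Dehydrosilylation may be slow for the bulky triisopropylsilyl enol ether, and Pd(OAc)2 may then attack the methyl enol ether (acetoxypalladation) instead. The fallback sets out from 19 and comes back at 21, bypassing 20. Both enol ethers would be solvolysed with HCl (cat.) in MeOH/HC(OMe)3 to give 12,12-dimethoxy-13,14,15,16-tetranorlabdan-6-one F6. Kinetic enolisation at C7 (LiN(i-Pr)2, THF, −78 °C) and trapping with PhSeBr would give 12,12-dimethoxy-7-(phenylselanyl)-13,14,15,16-tetranorlabdan-6-one F7. H2O2 and pyridine in CH2Cl2 at 0 °C would trigger selenoxide syn-elimination towards the α-face C8–H, the only β-hydrogen available, to give 21.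

Further compounds
F1 | step 9 | racemic 6-(triisopropylsilyloxy)drim-6-en-11-al (one enantiomer drawn) | O=C[C@H]1[C@@H](C)C=C(O[Si](C(C)C)(C(C)C)C(C)C)[C@H]2C(C)(C)CCC[C@@]21C
F2 | step 9 | racemic 6-(triisopropylsilyloxy)drim-6-en-11-ol (one enantiomer drawn) | OC[C@H]1[C@@H](C)C=C(O[Si](C(C)C)(C(C)C)C(C)C)[C@H]2C(C)(C)CCC[C@@]21C
F3 | step 9 | 6-(triisopropylsilyloxy)drim-6-en-11-yl (S)-2-methoxy-2-phenylacetate, 5α-H, 10β-methyl diastereomer | CO[C@H](C(=O)OC[C@H]1[C@@H](C)C=C(O[Si](C(C)C)(C(C)C)C(C)C)[C@H]2C(C)(C)CCC[C@@]21C)c1ccccc1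
F4 | step 9 | 6-(triisopropylsilyloxy)drim-6-en-11-ol, single enantiomer (5α-H, 10β-methyl) | OC[C@H]1[C@@H](C)C=C(O[Si](C(C)C)(C(C)C)C(C)C)[C@H]2C(C)(C)CCC[C@@]21C
F5 | step 14 | 8α-hydroxy-12,12-dimethoxy-6-oxo-13,14,15,16-tetranorlabdan-7α-yl trifluoromethanesulfonate | COC(OC)C[C@H]1[C@](C)(O)[C@H](OS(=O)(=O)C(F)(F)F)C(=O)[C@H]2C(C)(C)CCC[C@@]21C
F6 | step 11 | 12,12-dimethoxy-13,14,15,16-tetranorlabdan-6-one (8α-H) | COC(OC)C[C@H]1[C@@H](C)CC(=O)[C@H]2C(C)(C)CCC[C@@]21C
F7 | step 11 | 12,12-dimethoxy-7-(phenylselanyl)-13,14,15,16-tetranorlabdan-6-one | COC(OC)C[C@H]1[C@@H](C)C([Se]c3ccccc3)C(=O)[C@H]2C(C)(C)CCC[C@@]21C
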